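## Retrosynthetic overview

1. The target gibberellin triacid ⇐ its trimethyl ester ⇐ ring D closed last by a SmI2 ketyl–alkyne cyclisation (C13–C16) on a ring A/B/C keto triester that carries a propargyl group on C8.
2. Key step: ring B is closed by an intramolecular Mukaiyama–Michael addition of the C6 silyl ketene acetal to C8 of the ketal-activated ring C enone; this creates the C8 quaternary centre and the cis B/C fusion.
3. The C9–C10 bond that joins the two halves comes from an Ireland–Claisen rearrangement of the ester made from a ring A acid and a ring C allylic alcohol.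
4. Ring A acid: meso 2-allylcyclohexane-1,3-dicarboxylic anhydride → alkaloid-catalysed desymmetrisation → C4 methylation → allyl cut down to CH2CO2Me. Ring C alcohol: cyclohexane-1,2-dione monoketal → enone → α-propargylation → CBS reduction.
5. Order of ring formation: rings A and C are made separately (two branches), then ring B (key Michael), then ring D.

Notation and assumption: atoms are labelled C1–C20 by the usual gibberellane numbering of the target (C7, C19, C20 carboxyl carbons; C18 methyl; C17 methylene), the target is called the target triacid, LiN(i-Pr)2, KN(SiMe3)2, SmI2 and LiSPr are used as commercial or pre-formed solutions, and the route is a design that has not been run, so stereochemical outcomes are predictions by analogy.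

## Route

Step 1
Reactants: 1 dimethyl 2-oxocyclohexane-1,3-dicarboxylate
Product: 2 dimethyl 2-{[(trifluoromethyl)sulfonyl]oxy}cyclohex-1-ene-1,3-dicarboxylate (racemic)
Conditions: NaH, Et2O, 0 °C; then Tf2O, 0 °C
Reagents that add atoms: trifluoromethanesulfonic anhydride, O=S(=O)(OS(=O)(=O)C(F)(F)F)C(F)(F)F
Why: Enol triflate formation by O-sulfonylation of the sodium enolate of the β-keto ester; the single stereocentre stays racemic because it is equilibrated in step 3.

Step 2
Reactants: 2 dimethyl 2-{[(trifluoromethyl)sulfonyl]oxy}cyclohex-1-ene-1,3-dicarboxylate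
Product: 3 dimethyl 2-(prop-2-en-1-yl)cyclohex-1-ene-1,3-dicarboxylate (racemic)
Conditions: allyltributylstannane, Pd(PPh3)4 (5 mol %), LiCl, THF, 65 °C
Reagents that add atoms: allyltributylstannane, C=CC[Sn](CCCC)(CCCC)CCCC
Why: Stille cross-coupling of the vinyl triflate on zerovalent palladium installs the allyl group on C5 that later becomes the C6–C7 acetate arm.

Step 3
Reactants: 3 dimethyl 2-(prop-2-en-1-yl)cyclohex-1-ene-1,3-dicarboxylate
Product: 4 dimethyl (1R,2r,3S)-2-(prop-2-en-1-yl)cyclohexane-1,3-dicarboxylate (meso)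
Conditions: Mg, MeOH, 0 °C to rt; then NaOMe (0.2 equiv), MeOH, reflux
Reagents that add atoms: none
Why: Dissolving-metal (Mg/MeOH) conjugate reduction of the α,β-unsaturated ester spares the isolated alkene, and alkoxide equilibration of both ester α-centres funnels the mixture to the all-equatorial meso isomer (esters cis to each other, allyl trans to both).

Step 4
Reactants: 4 dimethyl (1R,2r,3S)-2-(prop-2-en-1-yl)cyclohexane-1,3-dicarboxylate
Product: 5 (1R,2r,3S)-2-(prop-2-en-1-yl)cyclohexane-1,3-dicarboxylic acid (meso)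
Conditions: KOH, MeOH/H2O, reflux; then aq. HCl
Reagents that add atoms: potassium hydroxide, [K+].[OH-]
Why: Saponification of both esters; the all-equatorial configuration is the thermodynamic one and is kept.

Step 5
Reactants: 5 (1R,2r,3S)-2-(prop-2-en-1-yl)cyclohexane-1,3-dicarboxylic acid
Product: 6 (1R,5S,9r)-9-(prop-2-en-1-yl)-3-oxabicyclo[3.3.1]nonane-2,4-dione (meso)
Conditions: Ac2O, reflux
Reagents that add atoms: none
Why: Dehydration of the cis-1,3-diacid gives the bridged glutaric-type meso anhydride, with the allyl group anti to the anhydride bridge.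

Step 6
Reactants: 6 (1R,5S,9r)-9-(prop-2-en-1-yl)-3-oxabicyclo[3.3.1]nonane-2,4-dione
Product: 7 (1R,2S,3S)-3-(methoxycarbonyl)-2-(prop-2-en-1-yl)cyclohexane-1-carboxylic acid
Conditions: (DHQD)2AQN (0.1 equiv), MeOH (10 equiv), Et2O, −40 °C
Reagents that add atoms: methanol, CO
Why: Cinchona-alkaloid-catalysed desymmetrising alcoholysis of a meso anhydride, in which general-base delivery of methanol to one enantiotopic carbonyl fixes C5 in absolute terms (the quasi-enantiomeric (DHQ)2AQN gives the antipode if the sense proves opposite).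

Step 7
Reactants: 7 (1R,2S,3S)-3-(methoxycarbonyl)-2-(prop-2-en-1-yl)cyclohexane-1-carboxylic acid
Product: 8 (1R,2S,3R)-3-(methoxycarbonyl)-3-methyl-2-(prop-2-en-1-yl)cyclohexane-1-carboxylic acid
Conditions: LiN(i-Pr)2 (2.3 equiv), THF, −78 to −20 °C; MeI; then aq. HCl
Reagents that add atoms: iodomethane, CI
Why: Alkylation of the carboxylate/ester-enolate dianion, in which MeI attacks the exocyclic C4 enolate equatorially and anti to the neighbouring allyl arm, so the methyl ends trans and the C19 ester cis to that arm (sets C4).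

Step 8
Reactants: 8 (1R,2S,3R)-3-(methoxycarbonyl)-3-methyl-2-(prop-2-en-1-yl)cyclohexane-1-carboxylic acid
Product: 9 (1R,2S,3R)-2-(2-methoxy-2-oxoethyl)-3-(methoxycarbonyl)-3-methylcyclohexane-1-carboxylic acid
Conditions: O3, NaOH (5 equiv), MeOH/CH2Cl2, −78 °C; then aq. HCl to pH 3
Reagents that add atoms: ozone, [O-][O+]=O; methanol, CO
Why: Ozonolysis in methanolic NaOH (Marshall conditions) converts the terminal alkene directly into the one-carbon-shorter methyl ester, giving the C6–C7 arm only after all enolate chemistry on ring A is finished.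

Step 9
Reactants: 10 cyclohexanone
Product: 11 cyclohexane-1,2-dione
Conditions: SeO2, dioxane/H2O, 70 °C
Reagents that add atoms: selenium dioxide, O=[Se]=O
Why: Riley oxidation of the α-methylene group of the ketone.

Step 10
Reactants: 11 cyclohexane-1,2-dione
Product: 12 1,4-dioxaspiro[4.5]decan-6-one
Conditions: HOCH2CH2OH (1.0 equiv), TsOH (cat.), benzene, reflux (Dean–Stark)
Reagents that add atoms: ethylene glycol, OCCO
Why: Mono-ketalisation of the 1,2-dione; the ketal masks the future C13 ketone and blocks that α-position.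

Step 11
Reactants: 12 1,4-dioxaspiro[4.5]decan-6-one
Product: 13 trimethyl(1,4-dioxaspiro[4.5]dec-6-en-6-yloxy)silane
Conditions: LiN(i-Pr)2, Me3SiCl, THF, −78 °C
Reagents that add atoms: chlorotrimethylsilane, C[Si](C)(C)Cl
Why: Enolisation can occur only toward the single α-CH2, giving one silyl enol ether.

Step 12
Reactants: 13 trimethyl(1,4-dioxaspiro[4.5]dec-6-en-6-yloxy)silane
Product: 14 1,4-dioxaspiro[4.5]dec-7-en-6-one
Conditions: Pd(OAc)2 (10 mol %), O2 (1 atm), DMSO, 40 °C
Reagents that add atoms: none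
Why: Saegusa–Ito oxidation (palladium enolate, β-hydride elimination) gives the enone under neutral conditions that the ketal tolerates.

Step 13
Reactants: 14 1,4-dioxaspiro[4.5]dec-7-en-6-one
Product: 15 7-[3-(trimethylsilyl)prop-2-yn-1-yl]-1,4-dioxaspiro[4.5]dec-8-en-6-one (racemic)
Conditions: KN(SiMe3)2, THF, −78 °C; then 3-bromo-1-(trimethylsilyl)prop-1-yne, −78 to −30 °C
Reagents that add atoms: 3-bromo-1-(trimethylsilyl)prop-1-yne, BrCC#C[Si](C)(C)C
Why: Deconjugative α-alkylation: with the α′ side blocked by the ketal, only γ-deprotonation is possible, and the linear dienolate is alkylated at its α-carbon (future C8).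

Step 14
Reactants: 15 7-[3-(trimethylsilyl)prop-2-yn-1-yl]-1,4-dioxaspiro[4.5]dec-8-en-6-one
Product: 16 7-[3-(trimethylsilyl)prop-2-yn-1-yl]-1,4-dioxaspiro[4.5]dec-7-en-6-one
Conditions: DBU (0.2 equiv), CH2Cl2, 0 °C
Reagents that add atoms: none
Why: Base-mediated reconjugation through the dienolate gives the thermodynamically favoured α-substituted conjugated enone.

Step 15
Reactants: 16 7-[3-(trimethylsilyl)prop-2-yn-1-yl]-1,4-dioxaspiro[4.5]dec-7-en-6-one
Product: 17 (6R)-7-[3-(trimethylsilyl)prop-2-yn-1-yl]-1,4-dioxaspiro[4.5]dec-7-en-6-ol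
Conditions: 2-methyl-CBS-oxazaborolidine (0.2 equiv, the enantiomer that delivers the (R)-carbinol), catecholborane, toluene, −78 °C; then H2O
Reagents that add atoms: none
Why: Corey–Bakshi–Shibata reduction, in which the quaternary ketal carbon is taken as the large group, delivers hydride to one face to give the (R)-carbinol (C14) whose configuration is later relayed to C9.

Step 16
Reactants: 9 (1R,2S,3R)-2-(2-methoxy-2-oxoethyl)-3-(methoxycarbonyl)-3-methylcyclohexane-1-carboxylic acid; 17 (6R)-7-[3-(trimethylsilyl)prop-2-yn-1-yl]-1,4-dioxaspiro[4.5]dec-7-en-6-ol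
Product: 18 allylic ester of acid 9 and alcohol 17 (C20–O–C14 ester; all stereocentres of both partners unchanged)
Conditions: 2,4,6-trichlorobenzoyl chloride, Et3N, THF, rt; then 17, DMAP, toluene, 40 °C
Reagents that add atoms: none
Why: Yamaguchi esterification through the mixed anhydride couples the hindered acid and the hindered secondary alcohol; C10 may epimerise without consequence because it is enolised in the next step.

Step 17
Reactants: 18 allylic ester of acid 9 and alcohol 17
Product: 22 ring-B-seco triester (ring A bonded through C10–C9 to ring C; C4 C5 C9 C10 as in the target), via bis-silyl ketene acetal 19 (not isolated), via rearranged silyl ester 20 (not isolated), via seco acid 21 (not isolated)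
Conditions: LiN(i-Pr)2 (2.4 equiv), Me3SiCl/Et3N, THF, −78 °C; then toluene, 80 °C; MeOH; then TMSCHN2, toluene/MeOH, 0 °C
Reagents that add atoms: (trimethylsilyl)diazomethane, C[Si](C)(C)C=[N+]=[N-]
Why: Ireland–Claisen rearrangement: both enolisable esters are trapped as silyl ketene acetals but only the allyl ester can undergo the [3,3] shift, which forms the C9–C10 bond suprafacially on the ring C face that carried the C14 oxygen (sets C9) and on the ring A face trans to the C5 arm and away from the axial C4 ester (sets C10); TMSCHN2 then caps the hindered acid.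

Step 18
Reactants: 22 ring-B-seco triester
Product: 26 ring A/B/C keto triester (C13 ketone; C8 propargyl cis to H9; C4 C5 C6 C8 C9 C10 as in the target), via silyl ketene acetal 23 (not isolated), via cyclised enol ether 24 (not isolated), via silylalkyne ketone 25 (not isolated)
Conditions: LiN(i-Pr)2 (1.2 equiv), Me3SiCl, THF, −78 °C; solvent change to CH2Cl2; Me3SiOTf (0.3 equiv), −78 to −40 °C; aq. HCl/THF, 0 °C; then NaOMe (0.3 equiv), MeOH, rt
Reagents that add atoms: water, O
Why: Intramolecular Mukaiyama–Michael addition: Me3SiOTf opens the allylic ketal to a vinylogous oxocarbenium ion (an activated enone) that the C6 silyl ketene acetal attacks 5-exo at C8, the short tether forcing attack on the ring C face that carries C10 (cis B/C fusion, propargyl cis to H9, sets C8), after which NaOMe equilibrates C6 to the more stable ester trans to C4 and removes the alkyne silyl group.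

Step 19
Reactants: 26 ring A/B/C keto triester
Product: 27 trimethyl ester of the target triacid
Conditions: SmI2 (3 equiv), HMPA, t-BuOH, THF, 0 °C
Reagents that add atoms: none
Why: SmI2-mediated ketyl–alkyne radical cyclisation (5-exo-dig): the C13 ketyl adds to the internal alkyne carbon C16 and the vinyl radical is reduced and protonated, giving the bridgehead tertiary alcohol and the exocyclic methylene, with C13 fixed by the bicyclo[3.2.1]octane geometry.

Step 20
Reactants: 27 trimethyl ester of the target triacid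
Product: 28 the target triacid (ent-13-hydroxygibberell-16-ene-7,19,20-trioic acid)
Conditions: LiSPr, HMPA, rt to 50 °C; then aq. HCl to pH 3, 0 °C
Reagents that add atoms: none
Why: SN2 demethylation of the three methyl esters by thiolate works on the neopentyl C19 and C20 esters that resist hydrolysis and leaves the tertiary allylic alcohol and the alkene untouched.

## Compound list

1 | dimethyl 2-oxocyclohexane-1,3-dicarboxylate | COC(=O)C1CCCC(C(=O)OC)C1=O | starting material
2 | dimethyl 2-{[(trifluoromethyl)sulfonyl]oxy}cyclohex-1-ene-1,3-dicarboxylate (racemic) | COC(=O)C1CCCC(C(=O)OC)=C1OS(=O)(=O)C(F)(F)F | intermediate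
3 | dimethyl 2-(prop-2-en-1-yl)cyclohex-1-ene-1,3-dicarboxylate (racemic) | COC(=O)C1CCCC(C(=O)OC)=C1CC=C | intermediate
4 | dimethyl (1R,2r,3S)-2-(prop-2-en-1-yl)cyclohexane-1,3-dicarboxylate (meso; esters cis, allyl trans to both) | COC(=O)[C@@H]1CCC[C@H](C(=O)OC)[C@H]1CC=C | intermediate
5 | (1R,2r,3S)-2-(prop-2-en-1-yl)cyclohexane-1,3-dicarboxylic acid (meso) | OC(=O)[C@@H]1CCC[C@H](C(=O)O)[C@H]1CC=C | intermediate
6 | (1R,5S,9r)-9-(prop-2-en-1-yl)-3-oxabicyclo[3.3.1]nonane-2,4-dione (meso; allyl anti to the anhydride bridge) | O=C1OC(=O)[C@@H]2CCC[C@H]1[C@H]2CC=C | intermediate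
7 | (1R,2S,3S)-3-(methoxycarbonyl)-2-(prop-2-en-1-yl)cyclohexane-1-carboxylic acid | OC(=O)[C@@H]1CCC[C@H](C(=O)OC)[C@H]1CC=C | intermediate
8 | (1R,2S,3R)-3-(methoxycarbonyl)-3-methyl-2-(prop-2-en-1-yl)cyclohexane-1-carboxylic acid | OC(=O)[C@@H]1CCC[C@@](C)(C(=O)OC)[C@H]1CC=C | intermediate
9 | (1R,2S,3R)-2-(2-methoxy-2-oxoethyl)-3-(methoxycarbonyl)-3-methylcyclohexane-1-carboxylic acid (ring A acid) | OC(=O)[C@@H]1CCC[C@@](C)(C(=O)OC)[C@H]1CC(=O)OC | intermediate
10 | cyclohexanone | O=C1CCCCC1 | starting material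
11 | cyclohexane-1,2-dione | O=C1CCCCC1=O | intermediate
12 | 1,4-dioxaspiro[4.5]decan-6-one | O=C1CCCCC12OCCO2 | intermediate
13 | trimethyl(1,4-dioxaspiro[4.5]dec-6-en-6-yloxy)silane | C[Si](C)(C)OC1=CCCCC12OCCO2 | intermediate
14 | 1,4-dioxaspiro[4.5]dec-7-en-6-one | O=C1C=CCCC12OCCO2 | intermediate
15 | 7-[3-(trimethylsilyl)prop-2-yn-1-yl]-1,4-dioxaspiro[4.5]dec-8-en-6-one (racemic) | O=C1C(CC#C[Si](C)(C)C)C=CCC12OCCO2 | intermediate
16 | 7-[3-(trimethylsilyl)prop-2-yn-1-yl]-1,4-dioxaspiro[4.5]dec-7-en-6-one | O=C1C(CC#C[Si](C)(C)C)=CCCC12OCCO2 | intermediate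
17 | (6R)-7-[3-(trimethylsilyl)prop-2-yn-1-yl]-1,4-dioxaspiro[4.5]dec-7-en-6-ol (ring C alcohol) | O[C@@H]1C(CC#C[Si](C)(C)C)=CCCC12OCCO2 | intermediate
18 | (6R)-7-[3-(trimethylsilyl)prop-2-yn-1-yl]-1,4-dioxaspiro[4.5]dec-7-en-6-yl (1R,2S,3R)-2-(2-methoxy-2-oxoethyl)-3-(methoxycarbonyl)-3-methylcyclohexane-1-carboxylate | C[Si](C)(C)C#CCC1=CCCC2(OCCO2)[C@@H]1OC(=O)[C@@H]1CCC[C@@](C)(C(=O)OC)[C@H]1CC(=O)OC | intermediate
19 | bis-silyl ketene acetal of 18: C10=C20(OSiMe3)(O-allyl) and C6=C7(OMe)(OSiMe3) | C[Si](C)(C)C#CCC1=CCCC2(OCCO2)[C@@H]1OC(O[Si](C)(C)C)=C1CCC[C@@](C)(C(=O)OC)[C@H]1C=C(OC)O[Si](C)(C)C | intermediate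
20 | rearranged silyl ester: C9–C10 bond formed, C20 trimethylsilyl ester, C6=C7 silyl ketene acetal retained | C[Si](C)(C)C#CCC1=CC2(OCCO2)CC[C@H]1[C@]1(C(=O)O[Si](C)(C)C)CCC[C@@](C)(C(=O)OC)[C@H]1C=C(OC)O[Si](C)(C)C | intermediate
21 | seco acid: ring A (C4 Me/CO2Me, C5 CH2CO2Me, C10 CO2H) bonded C10–C9 to ring C (C8=C14 alkene, C13 ethylene ketal, C8 CH2C≡CSiMe3) | C[Si](C)(C)C#CCC1=CC2(OCCO2)CC[C@H]1[C@]1(C(=O)O)CCC[C@@](C)(C(=O)OC)[C@H]1CC(=O)OC | intermediate
22 | ring-B-seco triester: methyl ester of 21 (C4, C5, C9, C10 as in the target) | C[Si](C)(C)C#CCC1=CC2(OCCO2)CC[C@H]1[C@]1(C(=O)OC)CCC[C@@](C)(C(=O)OC)[C@H]1CC(=O)OC | intermediate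
23 | C6=C7 silyl ketene acetal of 22 | C[Si](C)(C)C#CCC1=CC2(OCCO2)CC[C@H]1[C@]1(C(=O)OC)CCC[C@@](C)(C(=O)OC)[C@H]1C=C(OC)O[Si](C)(C)C | intermediate
24 | cyclised enol ether: ring B closed (C6–C8), C13=C14 enol ether bearing OCH2CH2OSiMe3, C6 epimers | C[Si](C)(C)C#CC[C@]12C=C(OCCO[Si](C)(C)C)CC[C@H]1[C@]1(C(=O)OC)CCC[C@@](C)(C(=O)OC)[C@H]1C2C(=O)OC | intermediate
25 | silylalkyne ketone: ring A/B/C triester with C13 ketone and C8 CH2C≡CSiMe3, C6 epimers | C[Si](C)(C)C#CC[C@]12CC(=O)CC[C@H]1[C@]1(C(=O)OC)CCC[C@@](C)(C(=O)OC)[C@H]1C2C(=O)OC | intermediate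
26 | ring A/B/C keto triester: C13 ketone, C8 propargyl cis to H9, C7/C19/C20 methyl esters, C4, C5, C6, C8, C9, C10 as in the target | C#CC[C@]12CC(=O)CC[C@H]1[C@]1(C(=O)OC)CCC[C@@](C)(C(=O)OC)[C@H]1[C@@H]2C(=O)OC | intermediate
27 | trimethyl ester of the target triacid (trimethyl ent-13-hydroxygibberell-16-ene-7,19,20-trioate) | C=C1C[C@]23C[C@@]1(O)CC[C@H]2[C@]1(C(=O)OC)CCC[C@@](C)(C(=O)OC)[C@H]1[C@@H]3C(=O)OC | intermediate
28 | the target triacid, the gibberellin named in the task (ent-13-hydroxygibberell-16-ene-7,19,20-trioic acid) | C=C1C[C@]23C[C@@]1(O)CC[C@H]2[C@]1(C(=O)O)CCC[C@@](C)(C(=O)O)[C@H]1[C@@H]3C(=O)O | target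

## Step count and risks

Total step count: 20. Longest linear sequence: 13 steps (steps 1–8, then 16–20); the second branch (steps 9–15, 7 steps) joins at step 16.

Three steps most likely to fail:

Step 15 (enantioselective reduction). The ketone is flanked by two bulky groups, so the ee of the CBS reduction is uncertain. Fallback: resolution through the chiral acid instead of catalyst control. It sets out from 16: NaBH4/CeCl3·7H2O in MeOH gives the racemic allylic alcohol F1. Yamaguchi esterification of F1 with enantiopure 9 gives 18 together with its C14 epimer, the diastereomeric ester F2, and the two are separated by chromatography. The route is rejoined at 18.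

Step 17 (Ireland–Claisen). It needs double enolisation and forms a congested bond between a quaternary and a tertiary carbon, and the face used at C10 also depends on the ketene acetal geometry. Fallback: carry the arm as an inert allyl group through the rearrangement and unveil the ester afterwards. It sets out from 8 (with 17): Yamaguchi esterification gives the allyl-armed ester F3, which has only one enolisable position. LiN(i-Pr)2/Me3SiCl, 80 °C and a methanol quench give the rearranged acid F4. OsO4 (cat.)/NaIO4/2,6-lutidine cleaves only the unhindered terminal alkene to the aldehyde acid F5. NaClO2/NaH2PO4/2-methylbut-2-ene gives the diacid F6, and TMSCHN2 esterifies both acids to rejoin the route at 22.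

Step 18 (key ring B closure). A quaternary centre has to form within a trans-fused hydrindane, and 1,2-attack at the ketal carbon or loss of the silyl ketene acetal may compete. Fallback: enamine catalysis on the free enone instead of Lewis-acid activation of the ketal. It sets out from 22: i-Bu2AlH (1.1 equiv, CH2Cl2, −78 °C) reduces only the unhindered C7 ester to the aldehyde F7. Aq. HCl/THF frees the enone to give the keto aldehyde F8. Pyrrolidine/AcOH closes ring B by an intramolecular enamine Michael addition to give the cyclised aldehyde F9. NaClO2/NaH2PO4/2-methylbut-2-ene gives the acid F10, and TMSCHN2 gives 25, where the route is rejoined.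

Further compounds
F1 | step 15 | racemic 7-[3-(trimethylsilyl)prop-2-yn-1-yl]-1,4-dioxaspiro[4.5]dec-7-en-6-ol | OC1C(CC#C[Si](C)(C)C)=CCCC12OCCO2
F2 | step 15 | C14 epimer of ester 18 ((6S)-carbinol ester of acid 9) | C[Si](C)(C)C#CCC1=CCCC2(OCCO2)[C@H]1OC(=O)[C@@H]1CCC[C@@](C)(C(=O)OC)[C@H]1CC(=O)OC
F3 | step 17 | ester of allyl acid 8 with alcohol 17 | C[Si](C)(C)C#CCC1=CCCC2(OCCO2)[C@@H]1OC(=O)[C@@H]1CCC[C@@](C)(C(=O)OC)[C@H]1CC=C
F4 | step 17 | rearranged acid with C5 allyl arm (C9–C10 bond formed, C20 CO2H) | C[Si](C)(C)C#CCC1=CC2(OCCO2)CC[C@H]1[C@]1(C(=O)O)CCC[C@@](C)(C(=O)OC)[C@H]1CC=C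
F5 | step 17 | aldehyde acid (C5 CH2CHO arm, C20 CO2H) | C[Si](C)(C)C#CCC1=CC2(OCCO2)CC[C@H]1[C@]1(C(=O)O)CCC[C@@](C)(C(=O)OC)[C@H]1CC=O
F6 | step 17 | diacid (C7 and C20 CO2H, C19 CO2Me) | C[Si](C)(C)C#CCC1=CC2(OCCO2)CC[C@H]1[C@]1(C(=O)O)CCC[C@@](C)(C(=O)OC)[C@H]1CC(=O)O
F7 | step 18 | C7 aldehyde of 22 (C19 and C20 methyl esters, ketal intact) | C[Si](C)(C)C#CCC1=CC2(OCCO2)CC[C@H]1[C@]1(C(=O)OC)CCC[C@@](C)(C(=O)OC)[C@H]1CC=O
F8 | step 18 | keto aldehyde with free ring C enone | C[Si](C)(C)C#CCC1=CC(=O)CC[C@H]1[C@]1(C(=O)OC)CCC[C@@](C)(C(=O)OC)[C@H]1CC=O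
F9 | step 18 | cyclised C7 aldehyde (ring B closed, C13 ketone) | C[Si](C)(C)C#CC[C@]12CC(=O)CC[C@H]1[C@]1(C(=O)OC)CCC[C@@](C)(C(=O)OC)[C@H]1[C@@H]2C=O
F10 | step 18 | cyclised C7 acid (ring B closed, C13 ketone) | C[Si](C)(C)C#CC[C@]12CC(=O)CC[C@H]1[C@]1(C(=O)OC)CCC[C@@](C)(C(=O)OC)[C@H]1[C@@H]2C(=O)O
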